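**Plan**
- Retrosynthetic cuts, in order: the three O–Si bonds; C2–C3 of ring C (carbenoid C–H insertion); the C3=N2 bond (diazo transfer); the O1–CH2 ether bond between ring A and ring B (Mitsunobu); the three C–prenyl bonds (two on ring A by phenoxide C-alkylation, one on ring B by Stille coupling).
- Forward: rings A and B are bought as arenes (phloroacetophenone, 5-iodovanillin), decorated separately and joined through O1. Ring C is the only ring formed, in step 8.
- Enabling feature: in the open precursor, C2 is the CH2 of an O1–CH2–aryl(ring B) ether, so its C–H bonds are benzylic and alpha to oxygen. O1 (on C8a) and the C4 carbonyl (on C4a) are ortho on ring A, which places a carbenoid at C3 in a 1,6-relationship to those hydrogens.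
- Stereochemistry: C2 is the only stereocentre. It is set in step 8 by the chiral dirhodium carboxylate choosing one enantiotopic C2–H bond, and it is preserved by a buffered, non-basic desilylation.

Key step: step 8

Abbreviations: prenyl = 3-methylbut-2-en-1-yl; TBS = tert-butyldimethylsilyl; Rh2(PTTL)4 = dirhodium tetrakis[N-phthaloyl-tert-leucinate].

Assumption: the sense of induction of the insertion is not fixed by a close analogy, so the route is written with whichever enantiomer of Rh2(PTTL)4 favours (2S) in a pilot run.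

**Route**

Step 1
Reactants: 1 2',4',6'-trihydroxyacetophenone; 2 prenyl bromide
Product: 3 1-[2,4,6-trihydroxy-3,5-diprenylphenyl]ethanone
Conditions: 2 (2.2 equiv), KOH (10% aq), 0 °C → rt
Reagents that add atoms: none
Why: Phenoxide C-alkylation of a phloroglucinol: in water the polyanion of 1 reacts with the allylic bromide at its two free ring carbons (equivalent by symmetry), so twofold C-prenylation should be the main course, with O-alkylated and geminally dialkylated by-products removed by chromatography.

Step 2
Reactants: 3 1-[2,4,6-trihydroxy-3,5-diprenylphenyl]ethanone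
Product: 4 1-[2-hydroxy-4,6-bis(TBS-oxy)-3,5-diprenylphenyl]ethanone
Conditions: TBSCl (2.1 equiv), imidazole, DMF, 0 °C → rt
Reagents that add atoms: tert-butyldimethylsilyl chloride, CC(C)(C)[Si](C)(C)Cl
Why: Silyl ether formation under imidazole catalysis: the para phenol and one ortho phenol are capped, after which the remaining ortho phenol is locked in a hydrogen bond to the acetyl oxygen and should stay free with a limiting amount of TBSCl.

Step 3
Reactants: 5 5-iodovanillin
Product: 6 4-(TBS-oxy)-3-iodo-5-methoxybenzaldehyde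
Conditions: TBSCl, imidazole, DMF, rt
Reagents that add atoms: tert-butyldimethylsilyl chloride, CC(C)(C)[Si](C)(C)Cl
Why: Silyl ether formation: the acidic phenol of 5, although flanked by iodine and methoxy, should silylate as other 2,6-disubstituted phenols do under these conditions.

Step 4
Reactants: 6 4-(TBS-oxy)-3-iodo-5-methoxybenzaldehyde; 7 tributyl(prenyl)stannane
Product: 8 4-(TBS-oxy)-3-methoxy-5-prenylbenzaldehyde
Conditions: 7 (1.3 equiv), Pd(PPh3)4 (5 mol %), toluene, 100 °C
Reagents that add atoms: none
Why: Stille coupling: zerovalent palladium inserts into the aryl–iodine bond, the allylic stannane transmetallates, and reductive elimination at the less hindered allyl terminus should give the linear prenyl arene, the silyl ether and aldehyde being inert in neutral toluene.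

Step 5
Reactants: 8 4-(TBS-oxy)-3-methoxy-5-prenylbenzaldehyde
Product: 9 [4-(TBS-oxy)-3-methoxy-5-prenylphenyl]methanol
Conditions: NaBH4, MeOH–THF, 0 °C
Reagents that add atoms: none
Why: Borohydride reduction of an aromatic aldehyde is fast at 0 °C and should leave the hindered aryl silyl ether and the trisubstituted alkene untouched.

Step 6
Reactants: 4 1-[2-hydroxy-4,6-bis(TBS-oxy)-3,5-diprenylphenyl]ethanone; 9 [4-(TBS-oxy)-3-methoxy-5-prenylphenyl]methanol
Product: 10 1-{2-[4-(TBS-oxy)-3-methoxy-5-prenylbenzyloxy]-4,6-bis(TBS-oxy)-3,5-diprenylphenyl}ethanone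
Conditions: PPh3, DIAD, THF, 0 °C → rt
Reagents that add atoms: none
Why: Mitsunobu etherification: the chelated phenol of 4 is acidic enough to serve as pronucleophile and displaces the oxyphosphonium derivative of the primary benzylic alcohol under neutral conditions that spare the three silyl ethers, and since ring A has no free ring carbon only O-alkylation is possible.

Step 7
Reactants: 10 1-{2-[4-(TBS-oxy)-3-methoxy-5-prenylbenzyloxy]-4,6-bis(TBS-oxy)-3,5-diprenylphenyl}ethanone
Product: 12 diazomethyl ketone 2-diazo-1-{2-[4-(TBS-oxy)-3-methoxy-5-prenylbenzyloxy]-4,6-bis(TBS-oxy)-3,5-diprenylphenyl}ethanone, via trifluoroacetyl ketone 11 (not isolated)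
Conditions: LiN(SiMe3)2 (1.1 equiv), THF, −78 °C; CF3CO2CH2CF3, −78 °C; then MsN3, Et3N, H2O (1 equiv), MeCN, rt
Reagents that add atoms: methanesulfonyl azide, CS(=O)(=O)N=[N+]=[N-] (the two diazo nitrogens of 12); 2,2,2-trifluoroethyl trifluoroacetate, O=C(OCC(F)(F)F)C(F)(F)F (the trifluoroacetyl group of 11 only, lost again on the way to 12)
Why: Danheiser detrifluoroacetylative diazo transfer: the kinetic lithium enolate of the methyl ketone is C-trifluoroacetylated, the activated 1,3-diketone 11 accepts the diazo group from the sulfonyl azide, and retro-Claisen loss of the trifluoroacetyl group as the N-acylsulfonamide leaves the terminal diazoketone, the low temperature of the enolate stage being chosen to prevent migration of the ortho silyl group to the enolate oxygen.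

Step 8
Reactants: 12 diazomethyl ketone 2-diazo-1-{2-[4-(TBS-oxy)-3-methoxy-5-prenylbenzyloxy]-4,6-bis(TBS-oxy)-3,5-diprenylphenyl}ethanone
Product: 13 (2S)-5,7-bis(TBS-oxy)-2-[4-(TBS-oxy)-3-methoxy-5-prenylphenyl]-6,8-diprenylchroman-4-one
Conditions: Rh2(PTTL)4 (2 mol %, enantiomer as required for the (2S)-product), CH2Cl2, 0 °C, 12 added over 4 h by syringe pump, final 0.005 M
Reagents that add atoms: none
Why: The dirhodium carboxylate decomposes the diazoketone with loss of N2 to an electrophilic rhodium carbenoid at C3, which inserts into one C2–H bond of the O1–CH2–aryl group through a concerted, asynchronous three-centre transition state with hydride-like transfer of hydrogen and build-up of positive charge at C2. The closest known reaction type is the dirhodium-carboxylate-catalysed enantioselective C–H insertion of 2-alkoxyaryl alpha-diazoketones to chroman-4-ones. Ring C closes by 1,6-insertion to the six-membered pyranone, the only mode open because the 1,5-position is the oxygen O1 and not a carbon. C2 is the only new stereocentre and is controlled by the chiral carboxylate ligands, which distinguish the two enantiotopic benzylic hydrogens so that the (2S)-product should result with the catalyst enantiomer chosen as stated above. The step needs insertion to outrun oxonium ylide formation at O1 (with the 1,2-benzyl shift that would follow), silyl transfer from the C5 silyl ether and cyclopropanation of the prenyl alkenes: the C2–H bond is doubly activated by O1 and the electron-rich ring B, the silyl ether offers no C–H bond alpha to oxygen, the trisubstituted alkenes cannot reach the carbenoid within the molecule, and slow addition at high dilution suppresses bimolecular pathways.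

Step 9
Reactants: 13 (2S)-5,7-bis(TBS-oxy)-2-[4-(TBS-oxy)-3-methoxy-5-prenylphenyl]-6,8-diprenylchroman-4-one
Product: 14 (2S)-5,7-dihydroxy-2-(4-hydroxy-3-methoxy-5-prenylphenyl)-6,8-diprenylchroman-4-one (CNP0235424.1)
Conditions: Bu4NF, AcOH (1:1, 3.3 equiv each), THF, 0 °C
Reagents that add atoms: none
Why: Fluoride-mediated cleavage of aryl silyl ethers: with acetic acid as buffer each phenoxide is protonated as it forms, which should prevent the base-induced retro-oxa-Michael opening of ring C that would racemise C2, and the medium is far too weakly acidic to cyclise the prenyl groups onto the phenols.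

**Compound list**

1 | 2',4',6'-trihydroxyacetophenone | CC(=O)c1c(O)cc(O)cc1O | starting material
2 | prenyl bromide (1-bromo-3-methylbut-2-ene) | CC(C)=CCBr | starting material
3 | 1-[2,4,6-trihydroxy-3,5-diprenylphenyl]ethanone | CC(=O)c1c(O)c(CC=C(C)C)c(O)c(CC=C(C)C)c1O | intermediate
4 | 1-[2-hydroxy-4,6-bis(TBS-oxy)-3,5-diprenylphenyl]ethanone | CC(=O)c1c(O)c(CC=C(C)C)c(O[Si](C)(C)C(C)(C)C)c(CC=C(C)C)c1O[Si](C)(C)C(C)(C)C | intermediate
5 | 5-iodovanillin | COc1cc(C=O)cc(I)c1O | starting material
6 | 4-(TBS-oxy)-3-iodo-5-methoxybenzaldehyde | COc1cc(C=O)cc(I)c1O[Si](C)(C)C(C)(C)C | intermediate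
7 | tributyl(prenyl)stannane | CCCC[Sn](CCCC)(CCCC)CC=C(C)C | starting material
8 | 4-(TBS-oxy)-3-methoxy-5-prenylbenzaldehyde | COc1cc(C=O)cc(CC=C(C)C)c1O[Si](C)(C)C(C)(C)C | intermediate
9 | [4-(TBS-oxy)-3-methoxy-5-prenylphenyl]methanol | COc1cc(CO)cc(CC=C(C)C)c1O[Si](C)(C)C(C)(C)C | intermediate
10 | 1-{2-[4-(TBS-oxy)-3-methoxy-5-prenylbenzyloxy]-4,6-bis(TBS-oxy)-3,5-diprenylphenyl}ethanone | CC(=O)c1c(OCc2cc(OC)c(O[Si](C)(C)C(C)(C)C)c(CC=C(C)C)c2)c(CC=C(C)C)c(O[Si](C)(C)C(C)(C)C)c(CC=C(C)C)c1O[Si](C)(C)C(C)(C)C | intermediate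
11 | 4,4,4-trifluoro-1-{2-[4-(TBS-oxy)-3-methoxy-5-prenylbenzyloxy]-4,6-bis(TBS-oxy)-3,5-diprenylphenyl}butane-1,3-dione (trifluoroacetyl ketone, not isolated) | O=C(CC(=O)C(F)(F)F)c1c(OCc2cc(OC)c(O[Si](C)(C)C(C)(C)C)c(CC=C(C)C)c2)c(CC=C(C)C)c(O[Si](C)(C)C(C)(C)C)c(CC=C(C)C)c1O[Si](C)(C)C(C)(C)C | intermediate
12 | 2-diazo-1-{2-[4-(TBS-oxy)-3-methoxy-5-prenylbenzyloxy]-4,6-bis(TBS-oxy)-3,5-diprenylphenyl}ethanone | [N-]=[N+]=CC(=O)c1c(OCc2cc(OC)c(O[Si](C)(C)C(C)(C)C)c(CC=C(C)C)c2)c(CC=C(C)C)c(O[Si](C)(C)C(C)(C)C)c(CC=C(C)C)c1O[Si](C)(C)C(C)(C)C | intermediate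
13 | (2S)-5,7-bis(TBS-oxy)-2-[4-(TBS-oxy)-3-methoxy-5-prenylphenyl]-6,8-diprenylchroman-4-one | COc1cc([C@@H]2CC(=O)c3c(O[Si](C)(C)C(C)(C)C)c(CC=C(C)C)c(O[Si](C)(C)C(C)(C)C)c(CC=C(C)C)c3O2)cc(CC=C(C)C)c1O[Si](C)(C)C(C)(C)C | intermediate
14 | (2S)-5,7-dihydroxy-2-(4-hydroxy-3-methoxy-5-prenylphenyl)-6,8-diprenylchroman-4-one | COc1cc([C@@H]2CC(=O)c3c(O)c(CC=C(C)C)c(O)c(CC=C(C)C)c3O2)cc(CC=C(C)C)c1O | target

**Totals and risks**

Total step count: 9. Longest linear sequence: 7 steps (5 → 14, steps 3 to 9); the ring A branch (1 → 14) is 6 steps.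

Steps most likely to fail:

1. Step 8. The acceptor-only carbenoid may discriminate poorly between the two enantiotopic C2–H bonds. It may also be diverted to the oxonium ylide at O1 followed by a 1,2-benzyl shift, or to silyl transfer from the neighbouring silyl ether. Fallback: ring C is closed at O1–C2 instead, and the configuration is taken from a kinetic resolution. Setting out from phenol ketone 4 and aldehyde 8, amine-mediated condensation (pyrrolidine, MeCN, 4 Å molecular sieves, 40 °C) should give the (E)-2'-hydroxychalcone F1. Under the same conditions F1 should close by oxa-Michael addition to the racemic tris-silyl flavanone F2. Transfer hydrogenation of F2 with Cp*RhCl[(R,R)-TsDPEN] and HCO2H–Et3N in EtOAc at rt, stopped near half conversion, is a known kinetic resolution of flavanones. The (2R)-enantiomer is expected to be reduced to the (2R,4R)-cis-flavan-4-ol F3 while the (2S)-enantiomer remains; the catalyst antipode is used if the opposite sense is found. Chromatography removes F3, and the route is rejoined at 13.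

2. Step 6. The hindered, hydrogen-bonded phenol may react too slowly, so that the activated benzylic alcohol alkylates the reduced azodicarboxylate or ionises and oligomerises. Fallback: a silver-promoted Williamson etherification with a preformed halide. Setting out from alcohol 9, Appel bromination (CBr4, PPh3, CH2Cl2, 0 °C) should give 4-(TBS-oxy)-3-methoxy-5-prenylbenzyl bromide F4, which is used at once. Alkylation of phenol 4 with F4 promoted by Ag2O (toluene, rt, dark) should form the same ether without a base strong enough to strip the silyl ethers. The route is rejoined at 10.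

3. Step 7. The ortho silyl group may migrate from the phenol oxygen to the enolate oxygen, trifluoroacetylation of the twisted, doubly ortho-substituted ketone may be incomplete, or a silyl ether may be lost in the aqueous amine stage. Fallback: a diazo transfer that needs no metal enolate. Setting out from ketone 10, heating with N,N-dimethylformamide dimethyl acetal (toluene, 100 °C) should give the (E)-enaminone F5. Treatment of F5 with tosyl azide (MeCN, rt to 40 °C) is expected to proceed by cycloaddition to the enamine double bond and cycloreversion, expelling the N-sulfonyl formamidine. The route is rejoined at diazoketone 12.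

**Further compounds**

F1 | step 8 | (E)-1-[2-hydroxy-4,6-bis(TBS-oxy)-3,5-diprenylphenyl]-3-[4-(TBS-oxy)-3-methoxy-5-prenylphenyl]prop-2-en-1-one | COc1cc(/C=C/C(=O)c2c(O)c(CC=C(C)C)c(O[Si](C)(C)C(C)(C)C)c(CC=C(C)C)c2O[Si](C)(C)C(C)(C)C)cc(CC=C(C)C)c1O[Si](C)(C)C(C)(C)C
F2 | step 8 | racemic 5,7-bis(TBS-oxy)-2-[4-(TBS-oxy)-3-methoxy-5-prenylphenyl]-6,8-diprenylchroman-4-one | COc1cc(C2CC(=O)c3c(O[Si](C)(C)C(C)(C)C)c(CC=C(C)C)c(O[Si](C)(C)C(C)(C)C)c(CC=C(C)C)c3O2)cc(CC=C(C)C)c1O[Si](C)(C)C(C)(C)C
F3 | step 8 | (2R,4R)-5,7-bis(TBS-oxy)-2-[4-(TBS-oxy)-3-methoxy-5-prenylphenyl]-6,8-diprenylchroman-4-ol | COc1cc([C@H]2C[C@@H](O)c3c(O[Si](C)(C)C(C)(C)C)c(CC=C(C)C)c(O[Si](C)(C)C(C)(C)C)c(CC=C(C)C)c3O2)cc(CC=C(C)C)c1O[Si](C)(C)C(C)(C)C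
F4 | step 6 | 4-(TBS-oxy)-3-methoxy-5-prenylbenzyl bromide | COc1cc(CBr)cc(CC=C(C)C)c1O[Si](C)(C)C(C)(C)C
F5 | step 7 | (E)-3-(dimethylamino)-1-{2-[4-(TBS-oxy)-3-methoxy-5-prenylbenzyloxy]-4,6-bis(TBS-oxy)-3,5-diprenylphenyl}prop-2-en-1-one | CN(C)/C=C/C(=O)c1c(OCc2cc(OC)c(O[Si](C)(C)C(C)(C)C)c(CC=C(C)C)c2)c(CC=C(C)C)c(O[Si](C)(C)C(C)(C)C)c(CC=C(C)C)c1O[Si](C)(C)C(C)(C)C
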